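**Retrosynthetic overview** (carotenoid numbering; the hydroxylated ring is ring B, the unsubstituted ring is ring A)
1. Ester C–O bond, made last: target ⇒ (3R)-β-cryptoxanthin + palmitoleic acid (carbodiimide esterification, C3–O bond untouched).
2. C7=C8 olefin (Wittig, C30 + C10): ⇒ commercial β-apo-8'-carotenal, which brings ring A preformed, + the ring B salt [(4R)-4-hydroxy-2,6,6-trimethylcyclohexenyl]methyl-PPh3+.
3. Ring B, the only ring built (step 3): cyclase-type cation–olefin closure C1–C6 of an acyclic, 3-oxygenated ψ-type allylic phosphonium salt. The C1 tertiary cation comes from a protonated isopropenyl terminus, loss of H-6 gives the β double bond, and the C3 carbinol is already in place.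
4. Acyclic salt ⇒ myrcene-type dienol (4S)-2-methyl-6-methylideneocta-1,7-dien-4-ol, by 1,4-addition of Ph3P/H+ to the diene in the same flask as the cyclisation.
5. Dienol ⇒ (S)-epichlorohydrin as the C3 linchpin: its two CH2 arms take an isopropenyl (C1 side) and a buta-1,3-dien-2-yl (C5–C7 side) Grignard reagent; all stereochemistry comes from this one centre.

Assumption: the target is all-E (3R)-β,β-caroten-3-yl (9Z)-hexadec-9-enoate as drawn, and β-apo-8'-carotenal (bulk food colourant) and stabilised chloroprene solution are taken as commercial.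

**Step 1**
Reactants: 1 (S)-epichlorohydrin; 2 isopropenylmagnesium bromide
Product: 4 (2S)-2-(2-methylprop-2-en-1-yl)oxirane, via chlorohydrin 3 (not isolated)
Conditions: CuI (10 mol %), THF, −40 → −20 °C; aq NH4Cl; crude 3 + powdered NaOH, Et2O, rt; distil
Reagents that add atoms: none
Why: Copper-catalysed Grignard opening of the epoxide (SN2 at the unsubstituted CH2, faster than chloride displacement) followed by base-induced ring closure of the chlorohydrin (intramolecular Williamson etherification) moves the oxirane to the other arm without breaking the C–O bond at the stereocentre, so the (S) centre of 1 becomes the (S) centre of 4 and later C3 of ring B.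

**Step 2**
Reactants: 4 (2S)-2-(2-methylprop-2-en-1-yl)oxirane; 5 chloroprene
Product: 7 (4S)-2-methyl-6-methylideneocta-1,7-dien-4-ol, via butadienyl Grignard reagent 6 (not isolated)
Conditions: 5, Mg, ZnCl2 (2 mol %), THF, 40 °C; then CuI (10 mol %), 4, THF, −30 → 0 °C; aq NH4Cl
Reagents that add atoms: none
Why: CuI-catalysed opening of a terminal epoxide at CH2 by the 2-butadienyl Grignard reagent (the reaction type used to make ipsenol from 2-isobutyloxirane) installs the 2-substituted butadiene, a latent C5=C6–C7 ψ-end unit, with the carbinol stereocentre untouched.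

**Step 3**
Reactants: 7 (4S)-2-methyl-6-methylideneocta-1,7-dien-4-ol
Product: 11 {[(4R)-4-hydroxy-2,6,6-trimethylcyclohex-1-en-1-yl]methyl}(triphenyl)phosphonium bromide, via dienyl trifluoroacetate 8 (not isolated), via acyclic phosphonium salt 9 (not isolated), via cyclised trifluoroacetate salt 10 (not isolated)
Conditions: Ph3P (1.05 equiv), (CF3CO)2O (1.05 equiv), CH2Cl2, 0 °C → rt (40 °C if slow), 24 h; MsOH (8 equiv), 0 °C → rt, 2 h; MeOH/aq NaHCO3, 0 °C; CH2Cl2 extract washed with aq NaBr; crystallise
Reagents that add atoms: triphenylphosphine, c1ccc(cc1)P(c1ccccc1)c1ccccc1; sodium bromide, [Na+].[Br-]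
Why: Proposed new method: the hydroxyl is first masked in the flask as a non-participating trifluoroacetate (so it cannot trap the allyl cation as a dihydropyran or ionise later), the liberated CF3CO2H/Ph3P pair then adds 1,4 to the diene (tertiary allyl cation captured by Ph3P at the primary terminus, as in the known Ph3P·HBr addition to isoprene-type dienes, the isolated isopropenyl group being far less basic) to give the ψ-type allylic salt 9, and excess MsOH protonates the isopropenyl group to the C1 tertiary cation (the cation that lycopene β-cyclase generates), which is attacked by C6 in a 6-endo cation–olefin cyclisation and loses H-6 (acidified by the adjacent CH2PPh3+) to give the tetrasubstituted β double bond, the closest known reactions being the H2SO4 cyclisations of pseudoionone to β-ionone and of geranyl aryl sulfones to β-cyclogeranyl sulfones; no bond at the carbinol carbon is made or broken, so (4S)-7 maps onto (4R)-11 (same spatial arrangement, changed CIP priorities), and the methanolic quench removes the trifluoroacetate while NaBr fixes the counter-ion.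

**Step 4**
Reactants: 11 {[(4R)-4-hydroxy-2,6,6-trimethylcyclohex-1-en-1-yl]methyl}(triphenyl)phosphonium bromide; 12 β-apo-8'-carotenal
Product: 14 (3R)-β-cryptoxanthin, via ylide 13 (not isolated)
Conditions: NaOMe (1.5 equiv), CH2Cl2/MeOH, 0 °C → rt, Ar, dark; then n-heptane, reflux, 12 h; crystallise
Reagents that add atoms: none
Why: Wittig olefination of the α-methyl polyenal 12 with the semi-stabilised allylic ylide 13 (the C30 + C10 end-group coupling used for unsymmetrical carotenoids) forms C7=C8, NaOMe deprotonates only the allylic β-type salt (any α or γ double-bond isomer carried over from step 3 would need a far stronger base and is washed out), the free 3-OH is inert, the strained 7Z isomer relaxes to all-E on heating, and the stereocentre is not involved.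

**Step 5**
Reactants: 14 (3R)-β-cryptoxanthin; 15 palmitoleic acid
Product: 16 (3R)-β-cryptoxanthin palmitoleate (target CNP0382087.1)
Conditions: DCC (1.3 equiv), DMAP (0.2 equiv), CH2Cl2, rt, Ar, dark
Reagents that add atoms: none
Why: Steglich esterification (DCC/DMAP, acylpyridinium transfer to the secondary alcohol) forms the ester with retention at C3 because only the O–H bond is broken, under neutral conditions that leave the polyene and the 9Z olefin untouched.

**Compound list**
1 | (S)-epichlorohydrin, (2S)-2-(chloromethyl)oxirane | ClC[C@@H]1CO1 | starting material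
2 | isopropenylmagnesium bromide (prop-1-en-2-ylmagnesium bromide, THF solution) | CC(=C)[Mg]Br | starting material
3 | (2S)-1-chloro-4-methylpent-4-en-2-ol | O[C@@H](CC(C)=C)CCl | intermediate (not isolated)
4 | (2S)-2-(2-methylprop-2-en-1-yl)oxirane | C=C(C)C[C@H]1CO1 | intermediate
5 | chloroprene (2-chlorobuta-1,3-diene) | C=CC(Cl)=C | starting material
6 | buta-1,3-dien-2-ylmagnesium chloride | C=CC(=C)[Mg]Cl | intermediate (not isolated)
7 | (4S)-2-methyl-6-methylideneocta-1,7-dien-4-ol | O[C@@H](CC(C)=C)CC(=C)C=C | intermediate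
8 | (4S)-2-methyl-6-methylideneocta-1,7-dien-4-yl trifluoroacetate | FC(F)(F)C(=O)O[C@@H](CC(C)=C)CC(=C)C=C | intermediate (not isolated)
9 | [(2E,5S)-3,7-dimethyl-5-(trifluoroacetoxy)octa-2,7-dien-1-yl](triphenyl)phosphonium trifluoroacetate (2E drawn; the 2E/2Z mixture cyclises to the same ring) | [O-]C(=O)C(F)(F)F.FC(F)(F)C(=O)O[C@@H](CC(C)=C)C/C(C)=C/C[P+](c1ccccc1)(c1ccccc1)c1ccccc1 | intermediate (not isolated)
10 | {[(4R)-2,6,6-trimethyl-4-(trifluoroacetoxy)cyclohex-1-en-1-yl]methyl}(triphenyl)phosphonium salt (drawn as trifluoroacetate) | [O-]C(=O)C(F)(F)F.FC(F)(F)C(=O)O[C@@H]1CC(C)=C(C[P+](c2ccccc2)(c2ccccc2)c2ccccc2)C(C)(C)C1 | intermediate (not isolated)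
11 | {[(4R)-4-hydroxy-2,6,6-trimethylcyclohex-1-en-1-yl]methyl}(triphenyl)phosphonium bromide (ring B salt) | [Br-].O[C@@H]1CC(C)=C(C[P+](c2ccccc2)(c2ccccc2)c2ccccc2)C(C)(C)C1 | intermediate
12 | β-apo-8'-carotenal (all-E C30 aldehyde carrying ring A) | O=C/C(C)=C/C=C/C(C)=C/C=C/C=C(C)/C=C/C=C(C)/C=C/C1=C(C)CCCC1(C)C | starting material
13 | {[(4R)-4-hydroxy-2,6,6-trimethylcyclohex-1-en-1-yl]methylidene}(triphenyl)phosphorane | O[C@@H]1CC(C)=C(C=P(c2ccccc2)(c2ccccc2)c2ccccc2)C(C)(C)C1 | intermediate (not isolated)
14 | (3R)-β-cryptoxanthin, all-E (3R)-β,β-caroten-3-ol | O[C@@H]1CC(C)=C(/C=C/C(C)=C/C=C/C(C)=C/C=C/C=C(C)/C=C/C=C(C)/C=C/C2=C(C)CCCC2(C)C)C(C)(C)C1 | intermediate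
15 | palmitoleic acid, (9Z)-hexadec-9-enoic acid | CCCCCC/C=C\CCCCCCCC(=O)O | starting material
16 | (3R)-β,β-caroten-3-yl (9Z)-hexadec-9-enoate | CCCCCC/C=C\CCCCCCCC(=O)O[C@@H]1CC(C)=C(/C=C/C(C)=C/C=C/C(C)=C/C=C/C=C(C)/C=C/C=C(C)/C=C/C2=C(C)CCCC2(C)C)C(C)(C)C1 | target

**Total step count:** 5. **Longest linear sequence:** 5 steps (1 → 4 → 7 → 11 → 14 → 16); 2, 5, 12 and 15 are bought.

**Three steps most likely to fail**

Step 3 is the riskiest. The cyclisation of an allylic phosphonium salt is unprecedented, the α/β/γ double-bond ratio is not secured, and the allyl cation of the first stage can be diverted by the isopropenyl group. The fallback sets out from 7 and comes back at 14. It replaces the phosphonium group by a benzothiazolyl sulfone, because acid cyclisation of geranyl-type aryl sulfones to β-cyclogeranyl sulfones is established, and it makes C7=C8 by Julia–Kocienski olefination. Compound 7 is trifluoroacetylated in the flask as in step 3 (compound 8), and the liberated CF3CO2H catalyses 1,4-hydrothiolation of the diene by 2-mercaptobenzothiazole to give (4S,6E)-8-(1,3-benzothiazol-2-ylsulfanyl)-2,6-dimethylocta-1,6-dien-4-yl trifluoroacetate F1. (NH4)6Mo7O24·4H2O with H2O2 in aqueous EtOH oxidises sulfur only, and its work-up hydrolyses the ester to give (4S,6E)-8-(1,3-benzothiazol-2-ylsulfonyl)-2,6-dimethylocta-1,6-dien-4-ol F2. MsOH in CH2Cl2 at 0 °C closes ring B to (1R)-4-[(1,3-benzothiazol-2-ylsulfonyl)methyl]-3,5,5-trimethylcyclohex-3-en-1-ol F3. F3 and 12 with LiN(SiMe3)2 (2.2 equiv, THF, −78 °C → rt), then the same thermal isomerisation, give 14.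

Step 4 is next. The hindered cyclogeranyl ylide may add too slowly to the weakly electrophilic, poorly soluble C30 polyenal or give intractable 7Z/7E mixtures. The fallback sets out from 11 and comes back at 14. It moves the hindered olefination to a small, reactive enal and finishes with C15 chemistry (C15 + C10 + C15). The ylide of 11 (LiN(SiMe3)2, 2 equiv, THF, −78 °C) is condensed with commercial (2E)-4-acetoxy-2-methylbut-2-enal to give (2E,4E)-5-[(4R)-4-hydroxy-2,6,6-trimethylcyclohex-1-en-1-yl]-3-methylpenta-2,4-dien-1-yl acetate F4. Ph3P·HBr in MeOH converts the allylic acetate into [(2E,4E)-5-[(4R)-4-hydroxy-2,6,6-trimethylcyclohex-1-en-1-yl]-3-methylpenta-2,4-dien-1-yl](triphenyl)phosphonium bromide F5. F5 with excess commercial (2E,4E,6E)-2,7-dimethylocta-2,4,6-trienedial and NaOMe gives (3R)-3-hydroxy-12'-apo-β-caroten-12'-al F6. F6 with the commercial ring A salt [(2E,4E)-3-methyl-5-(2,6,6-trimethylcyclohex-1-en-1-yl)penta-2,4-dien-1-yl](triphenyl)phosphonium bromide and NaOMe gives 14, so 12 is no longer needed.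

Step 2 is third. The chloroprene Grignard reagent is capricious to make (polymerisation) and can give allenic by-products. The fallback sets out from 4 and comes back at 7. It builds the diene by enyne metathesis instead of using a dienyl metal. Epoxide 4 is opened with LiC≡CH·H2NCH2CH2NH2 in DMSO to give (4S)-2-methylhept-1-en-6-yn-4-ol F7. Cross-enyne metathesis of F7 with ethylene (1 atm, CH2Cl2, rt) over the second-generation Grubbs catalyst RuCl2(=CHPh)(H2IMes)(PCy3) (5 mol %) gives 7; the 1,1-disubstituted isopropenyl group is a poor metathesis partner.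

**Further compounds**
F1 | step 3 | (4S,6E)-8-(1,3-benzothiazol-2-ylsulfanyl)-2,6-dimethylocta-1,6-dien-4-yl trifluoroacetate | FC(F)(F)C(=O)O[C@@H](CC(C)=C)C/C(C)=C/CSc1nc2ccccc2s1
F2 | step 3 | (4S,6E)-8-(1,3-benzothiazol-2-ylsulfonyl)-2,6-dimethylocta-1,6-dien-4-ol | O[C@@H](CC(C)=C)C/C(C)=C/CS(=O)(=O)c1nc2ccccc2s1
F3 | step 3 | (1R)-4-[(1,3-benzothiazol-2-ylsulfonyl)methyl]-3,5,5-trimethylcyclohex-3-en-1-ol | O[C@@H]1CC(C)=C(CS(=O)(=O)c2nc3ccccc3s2)C(C)(C)C1
F4 | step 4 | (2E,4E)-5-[(4R)-4-hydroxy-2,6,6-trimethylcyclohex-1-en-1-yl]-3-methylpenta-2,4-dien-1-yl acetate | CC(=O)OC/C=C(C)/C=C/C1=C(C)C[C@@H](O)CC1(C)C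
F5 | step 4 | [(2E,4E)-5-[(4R)-4-hydroxy-2,6,6-trimethylcyclohex-1-en-1-yl]-3-methylpenta-2,4-dien-1-yl](triphenyl)phosphonium bromide | [Br-].O[C@@H]1CC(C)=C(/C=C/C(C)=C/C[P+](c2ccccc2)(c2ccccc2)c2ccccc2)C(C)(C)C1
F6 | step 4 | (3R)-3-hydroxy-12'-apo-β-caroten-12'-al | O=C/C(C)=C/C=C/C=C(C)/C=C/C=C(C)/C=C/C1=C(C)C[C@@H](O)CC1(C)C
F7 | step 2 | (4S)-2-methylhept-1-en-6-yn-4-ol | O[C@@H](CC(C)=C)CC#C
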